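**Plan**

- Retrosynthesis: ring A of the flavone is taken back to its 5,8-dihydro form and then cut at C4a–C5 and C8–C8a. This leaves 2,3-dimethoxybutadiene and a 2-aryl-4-pyranone (ring C) carrying a phenylsulfinyl group on the carbon that becomes C4a.
- Enabling feature: ring A has its two methoxy groups on the neighbouring carbons C6 and C7 and only hydrogen on C5 and C8. That is the footprint of a 2,3-dimethoxybutadiene added across the C4a=C8a bond.
- The pyranone is cut at C2–C3, C5–C6 and O1–C6 (pyranone numbering) into 2,3,4-trimethoxybenzoyl chloride, (phenylthio)acetone and a formamide acetal carbon.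
- Forward order: ring B is bought as 2,3,4-trimethoxybenzoic acid; ring C is closed by enaminone acylation and acid cyclisation; sulfur is oxidised; ring A is closed by cycloaddition with loss of sulfenic acid and then aromatised.
- Stereochemistry: the target has no stereocentre. The sulfoxide sulfur and the two cis ring-fusion centres of the cycloadduct are transient and are erased by the elimination and the aromatisation.

Key step: step 5

Remark on the chemistry: sulfoxide 8 and adduct 10 are racemic (10 possibly as sulfur epimers), and the Z geometry drawn for the push-pull enaminones 3 and 6 is the expected one. None of this matters, because every one of these elements is destroyed before the target is reached.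

**Route**

Step 1
Reactants: 1 1-(phenylsulfanyl)propan-2-one ((phenylthio)acetone); 2 N,N-dimethylformamide dimethyl acetal
Product: 3 (Z)-4-(dimethylamino)-3-(phenylsulfanyl)but-3-en-2-one
Conditions: 2 (1.2 equiv), toluene, 90 °C, MeOH distilled off
Reagents that add atoms: none
Why: Enaminone formation by condensation of the formamide acetal with the methylene flanked by sulfur and the carbonyl group, which is far more acidic than the methyl group and should react selectively.

Step 2
Reactants: 4 2,3,4-trimethoxybenzoic acid
Product: 5 2,3,4-trimethoxybenzoyl chloride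
Conditions: (COCl)2 (1.3 equiv), DMF (cat.), CH2Cl2, 0 °C to rt; evaporate and use crude
Reagents that add atoms: oxalyl chloride, O=C(Cl)C(Cl)=O
Why: Standard acid chloride formation through the Vilsmeier-type chloroiminium catalyst, mild enough for the three aryl methyl ethers.

Step 3
Reactants: 3 (Z)-4-(dimethylamino)-3-(phenylsulfanyl)but-3-en-2-one; 5 2,3,4-trimethoxybenzoyl chloride
Product: 7 5-(phenylsulfanyl)-2-(2,3,4-trimethoxyphenyl)-4H-pyran-4-one, via acylated enaminone diketone 6 (not isolated)
Conditions: LiN(SiMe3)2 (2.2 equiv), THF, −78 °C; then 5, −78 to −20 °C; then 2 M HCl, THF, rt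
Reagents that add atoms: none
Why: Claisen-type C-acylation of the kinetic methyl-ketone enolate of a vinylogous amide (its only enolisable position), followed by acid-induced attack of the aroyl enol oxygen on the aminomethylene carbon with loss of dimethylamine, a known way to 4-pyranones that carry a substituent next to the carbonyl group.

Step 4
Reactants: 7 5-(phenylsulfanyl)-2-(2,3,4-trimethoxyphenyl)-4H-pyran-4-one
Product: 8 5-(phenylsulfinyl)-2-(2,3,4-trimethoxyphenyl)-4H-pyran-4-one (racemic at sulfur)
Conditions: mCPBA (1.0 equiv), CH2Cl2, −78 to 0 °C; aq NaHCO3 wash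
Reagents that add atoms: mCPBA (3-chloroperoxybenzoic acid), O=C(OO)c1cccc(Cl)c1
Why: Chemoselective sulfide-to-sulfoxide oxidation with one equivalent of peracid at low temperature, where sulfur should react far faster than the electron-poor pyranone double bonds or the arenes.

Step 5
Reactants: 8 5-(phenylsulfinyl)-2-(2,3,4-trimethoxyphenyl)-4H-pyran-4-one; 9 2,3-dimethoxybuta-1,3-diene
Product: 11 6,7-dimethoxy-2-(2,3,4-trimethoxyphenyl)-5,8-dihydro-4H-chromen-4-one, via cis-fused sulfinyl cycloadduct 10 (not isolated)
Conditions: 9 (5 equiv), 2,6-lutidine (0.2 equiv), BHT (cat.), toluene, 110 °C, sealed tube; filtration through basic alumina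
Reagents that add atoms: none
Why: Proposed new method: the C5=C6 bond of 8 bears the ring carbonyl and the sulfinyl group on the same carbon and should therefore serve as the electron-poor 2π partner in a normal-demand Diels–Alder reaction with the electron-rich diene 9; the six-membered carbocycle (future ring A) closes by a concerted, suprafacial [4+2] cycloaddition that forms C4a–C5 and C8–C8a at once. The closest known reaction types are Diels–Alder additions of 2-sulfinyl enones, sulfinyl quinones and 3-acyl- or 3-cyanochromones to electron-rich dienes, several of them followed by loss of sulfenic acid, whereas a monocyclic 3-sulfinyl-4-pyranone has not been used as the dienophile. The two stereocentres of adduct 10 (C4a and C8a) are fixed as cis by the suprafacial addition to the ring double bond, so the C8a hydrogen lies syn to the sulfinyl group and the thermal syn (Ei) elimination of benzenesulfenic acid can follow in the same pot, restoring C4a=C8a and erasing both centres. The step needs site selectivity for C5=C6 over the aryl-bearing C2=C3 bond, which the twofold activation by carbonyl and sulfinyl groups and the steric shielding of C2 by the ortho-substituted aryl ring should secure, and it needs no regiocontrol because 9 is symmetric. Elimination toward C8a–H is favoured since it regenerates the conjugated 4-pyranone, and a minor loss of a C5 hydrogen would only give an isomer at the same oxidation level that step 6 would aromatise to the same flavone; the lutidine buffer keeps the acid-labile bis(enol ether) of 11 intact.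

Step 6
Reactants: 11 6,7-dimethoxy-2-(2,3,4-trimethoxyphenyl)-5,8-dihydro-4H-chromen-4-one
Product: 12 6,7-dimethoxy-2-(2,3,4-trimethoxyphenyl)-4H-chromen-4-one (target)
Conditions: DDQ (1.1 equiv), toluene, 0 °C to rt
Reagents that add atoms: none
Why: Quinone dehydrogenation of a 1,4-cyclohexadiene (hydride abstraction from an allylic CH2 next to an enol ether, then proton loss), driven by the aromatisation of ring A.

**Compound list**

1 | 1-(phenylsulfanyl)propan-2-one | CC(=O)CSc1ccccc1 | starting material
2 | N,N-dimethylformamide dimethyl acetal | COC(OC)N(C)C | starting material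
3 | (Z)-4-(dimethylamino)-3-(phenylsulfanyl)but-3-en-2-one | CC(=O)/C(Sc1ccccc1)=C/N(C)C | intermediate
4 | 2,3,4-trimethoxybenzoic acid | COc1ccc(C(=O)O)c(OC)c1OC | starting material
5 | 2,3,4-trimethoxybenzoyl chloride | COc1ccc(C(Cl)=O)c(OC)c1OC | intermediate
6 | (Z)-5-(dimethylamino)-4-(phenylsulfanyl)-1-(2,3,4-trimethoxyphenyl)pent-4-ene-1,3-dione (not isolated) | COc1ccc(C(=O)CC(=O)/C(Sc2ccccc2)=C/N(C)C)c(OC)c1OC | intermediate
7 | 5-(phenylsulfanyl)-2-(2,3,4-trimethoxyphenyl)-4H-pyran-4-one | COc1ccc(-c2cc(=O)c(Sc3ccccc3)co2)c(OC)c1OC | intermediate
8 | 5-(phenylsulfinyl)-2-(2,3,4-trimethoxyphenyl)-4H-pyran-4-one, racemic at sulfur | COc1ccc(-c2cc(=O)c(S(=O)c3ccccc3)co2)c(OC)c1OC | intermediate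
9 | 2,3-dimethoxybuta-1,3-diene | C=C(OC)C(OC)=C | starting material
10 | cis-6,7-dimethoxy-4a-(phenylsulfinyl)-2-(2,3,4-trimethoxyphenyl)-4a,5,8,8a-tetrahydro-4H-chromen-4-one (sulfinyl group on C4a and hydrogen on C8a on the same face; racemic, either configuration at sulfur; not isolated) | COC1=C(OC)C[C@@]2(S(=O)c3ccccc3)C(=O)C=C(c3ccc(OC)c(OC)c3OC)O[C@H]2C1 | intermediate
11 | 6,7-dimethoxy-2-(2,3,4-trimethoxyphenyl)-5,8-dihydro-4H-chromen-4-one | COC1=C(OC)CC2=C(C1)C(=O)C=C(O2)c1ccc(OC)c(OC)c1OC | intermediate
12 | 6,7-dimethoxy-2-(2,3,4-trimethoxyphenyl)-4H-chromen-4-one | COc1cc2oc(-c3ccc(OC)c(OC)c3OC)cc(=O)c2cc1OC | target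

**Step count**

Total steps: 6. Longest linear sequence: 5 steps (steps 1, 3, 4, 5 and 6, starting from 1); step 2 prepares the second fragment.

**Steps most likely to fail**

Step 5 (proposed new method). The cycloaddition may not take place at all: the pyranone double bond may remain too weakly activated at temperatures the diene tolerates, and the diene may polymerise or be consumed by the sulfenic acid before an adduct forms. The fallback gives up the cycloaddition and builds the flavone by the Baker–Venkataraman sequence. It sets out from acid chloride 5, which would acylate commercial 1-(2-hydroxy-4,5-dimethoxyphenyl)ethanone (pyridine, DMAP cat., CH2Cl2) to give 2-acetyl-4,5-dimethoxyphenyl 2,3,4-trimethoxybenzoate F1. KOH in pyridine at 50 °C should bring about the acyl shift to 1-(2-hydroxy-4,5-dimethoxyphenyl)-3-(2,3,4-trimethoxyphenyl)propane-1,3-dione F2. H2SO4 in AcOH at 100 °C should then close ring C with loss of water, so the fallback comes back to the route at the target 12.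

Step 3. C-acylation of the enaminone enolate may lose out to O-acylation, to double acylation, or to proton transfer from the newly formed diketone to unreacted enolate. The fallback replaces the acylation by an aldol addition and an oxidation. It sets out from enaminone 3, whose lithium enolate (LiN(SiMe3)2, THF, −78 °C) would add to commercial 2,3,4-trimethoxybenzaldehyde to give racemic (Z)-5-(dimethylamino)-1-hydroxy-4-(phenylsulfanyl)-1-(2,3,4-trimethoxyphenyl)pent-4-en-3-one F3. Oxidation of the benzylic alcohol with MnO2 in CH2Cl2 should give diketone 6, and treatment with 2 M HCl in THF should close it to pyranone 7, where the fallback re-joins the route.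

Step 4. Oxidation at sulfur may run on to the sulfone, which cannot undergo the thermal syn-elimination, or may stall short of completion on the deactivated vinylic sulfide. The fallback moves the oxidation to the start and carries the sulfinyl group through the ring construction. It sets out from ketone 1, which NaIO4 in MeOH/H2O at 0 °C should oxidise cleanly to 1-(phenylsulfinyl)propan-2-one F4. Condensation with acetal 2 should give (Z)-4-(dimethylamino)-3-(phenylsulfinyl)but-3-en-2-one F5. Enolisation with LiN(SiMe3)2 and acylation with 5 should give (Z)-5-(dimethylamino)-4-(phenylsulfinyl)-1-(2,3,4-trimethoxyphenyl)pent-4-ene-1,3-dione F6, and acid cyclisation of F6 should deliver sulfoxide 8 directly, where the fallback comes back to the route.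

**Further compounds**

F1 | step 5 | 2-acetyl-4,5-dimethoxyphenyl 2,3,4-trimethoxybenzoate | COc1ccc(C(=O)Oc2cc(OC)c(OC)cc2C(C)=O)c(OC)c1OC
F2 | step 5 | 1-(2-hydroxy-4,5-dimethoxyphenyl)-3-(2,3,4-trimethoxyphenyl)propane-1,3-dione | COc1ccc(C(=O)CC(=O)c2cc(OC)c(OC)cc2O)c(OC)c1OC
F3 | step 3 | (Z)-5-(dimethylamino)-1-hydroxy-4-(phenylsulfanyl)-1-(2,3,4-trimethoxyphenyl)pent-4-en-3-one, racemic | COc1ccc(C(O)CC(=O)/C(Sc2ccccc2)=C/N(C)C)c(OC)c1OC
F4 | step 4 | 1-(phenylsulfinyl)propan-2-one, racemic | CC(=O)CS(=O)c1ccccc1
F5 | step 4 | (Z)-4-(dimethylamino)-3-(phenylsulfinyl)but-3-en-2-one, racemic | CC(=O)/C(=C/N(C)C)S(=O)c1ccccc1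
F6 | step 4 | (Z)-5-(dimethylamino)-4-(phenylsulfinyl)-1-(2,3,4-trimethoxyphenyl)pent-4-ene-1,3-dione, racemic | COc1ccc(C(=O)CC(=O)/C(=C/N(C)C)S(=O)c2ccccc2)c(OC)c1OC
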